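I began from the amounts: 1.50 equivalents of partner to substrate, with the same charge in each set-up.

| setting | Wednesday's | Friday's | Monday's | Thursday's |
|---|---|---|---|---|
| substrate | 0.30 M | 0.30 M | 0.30 M | 0.30 M |
| partner | 0.450 M | 0.450 M | 0.450 M | 0.450 M (fed, over 4.00 h) |
| remark | a single well-mixed tank run continuously and read at steady state, 80.0 h in it on average | one stirred flow tank at steady state, fed with the mixture as stated, mean residence time 8.0 h | everything together in a closed stirred flask, run for 8.0 h | all but partner at the start; partner goes in evenly over 4.00 h, the run ends at 8.0 h |
| time |  |  | 8.0 h | 8.0 h |

    substrate ⇌ intermediate A (K1 = 23, k1 = 0.0874 /h)
    substrate + partner → intermediate B (k2 = 0.666 /M/h)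
    substrate → intermediate C (k3 = 0.137 /h)
    intermediate C → side product (k4 = 0.0189 /h)
    intermediate B → target (k5 = 0.0649 /h)

- the stated concentrations are those of everything mixed, before any reaction; amounts are the same in each set-up
- the feed brings no volume worth counting
- run time (Monday's): 8.0 h

1. the set-up with the highest share of target in all that became target or side product, at the outlet or at the end ("none" if the first two lie within 2 percentage points) (Wednesday's / Friday's / Monday's / Thursday's / none)
2. share of target in all that became target or side product, at the outlet or at the end, Wednesday's
3. share of target in all that became target or side product, at the outlet or at the end, Friday's
4. share of target in all that became target or side product, at the outlet or at the end, Monday's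
5. share of target in all that became target or side product, at the outlet or at the end, Thursday's

I reckoned Monday's flask by hand. Substrate forks there: step 1 takes it to intermediate A, step 2 leads through intermediate B to target, and step 3 leads through intermediate C to side product. I took the symmetric case as the zero of the scale: an even fork between steps 2 and 3, with equal last steps, gives one target per side product. Monday's flask starts with a fork ratio of 2.19 and a last-step ratio of 3.43. Their product, at the full partner charge, is the selectivity factor, the target made per side product while both intermediates are young: 7.51. I took that as valid for a run of 8.0 h, which is shorter than the half-life of intermediate B by step 5, 10.7 h. The share of target is this factor over one plus the factor.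

The first way used the factor as it stood and gave 88.2%. The second way started from the balance. At the start, 57.2% of reacting substrate took partner, by the forward rates of steps 1 to 3. Carrying that start value through the whole substrate charge, I reckoned a remainder of 0.619 of the partner charge. Scaled by that fraction, the factor came to 4.65 and the share to 82.3%. The two ways parted by 6 percentage points, and each cheated. The first held partner at its full charge, and the second priced every bit of product at the final partner level. So I committed to the middle fraction, 0.809, which gave 85.9% for Monday's.

The forecast gave 67.4% for Wednesday's, 80.8% for Friday's, 84.6% for Monday's and 69.7% for Thursday's, and named Monday's as best, saying the second-order step “favours having substrate and partner together at high concentration from the start”. My Monday's number stood above its figure.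

The simulation named Monday's, with 67.4% for Wednesday's, 80.8% for Friday's, 84.6% for Monday's and 69.5% for Thursday's. Monday's flask ended with 66% of the partner charge left. Read backwards, 84.6% means 5.48 target per side product, a fraction 0.730 of the selectivity factor, which lies above that remaining partner. For the neighbour, Monday's flask with 0.27 M of partner, the factor scales to 4.51, and the same fraction predicts 76.7%; that flask gave 76.2%.

The numbers of this flask belong to no real substance.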